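**Retrosynthetic overview**
1. Goyazensolide ⇒ free the C15 alcohol and open the C3–O bond of the 3(2H)-furanone (ring C, closed last, across the ring) ⇒ ten-membered 4-hydroxy-2-ynone.
2. Ynone ⇒ C2–C3 and C3–C4, with C3 coming from CO (carbocycle, ring B, closed second) ⇒ seco vinyl iodide/terminal alkyne that already carries the C8 methacrylate.
3. Seco compound ⇒ C7–C8 chromium allylation, which completes the α-methylene lactone (ring A, formed first) and sets C7 and C8 ⇒ bromobutenolide (fragment A) + β-hydroxy aldehyde (fragment B).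
4. Fragment A ⇒ ring-closing metathesis, C6–O esterification, hydroalumination/iodination, asymmetric alkynylation of acrolein (sets C6).
5. Fragment B ⇒ alcohol oxidation, directed epoxide opening, Sharpless epoxidation (makes the C10–O bond and sets C10) of (E)-3-methylpent-2-en-4-yn-1-ol.

Assumption: atom labels C1–C15 follow germacrane numbering of the target (C1 ketone, C3 enol-ether carbon, C6 lactone carbinol, C8 ester carbinol, C10 quaternary carbon, C15 CH2OH). Compounds 1, 2, 6, 9 and 15 are taken as catalogue chemicals.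

Step 1
Reactants: 1 acrolein; 2 tert-butyldimethyl(prop-2-yn-1-yloxy)silane
Product: 3 (3S)-6-[(tert-butyldimethylsilyl)oxy]hex-1-en-4-yn-3-ol
Conditions: Me2Zn (3 equiv), (R,R)-ProPhenol (10 mol %), Ph3PO (20 mol %), toluene, 4 °C
Reagents that add atoms: none
Why: Zinc–ProPhenol catalysed asymmetric alkynylation of an aldehyde, in which the dinuclear zinc complex of the (R,R) ligand holds the alkynyl group and acrolein side by side and delivers the alkyne 1,2 to the Re face, setting C6 as S (the same spatial arrangement is called 6R in the target).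

Step 2
Reactants: 3 (3S)-6-[(tert-butyldimethylsilyl)oxy]hex-1-en-4-yn-3-ol
Product: 5 (3S,4Z)-6-[(tert-butyldimethylsilyl)oxy]-5-iodohexa-1,4-dien-3-ol, via cyclic alkenylalanate 4 (not isolated)
Conditions: NaAlH2(OCH2CH2OMe)2 (Red-Al, 1.5 equiv), THF, 0 °C; then N-iodosuccinimide, −78 °C
Reagents that add atoms: N-iodosuccinimide, O=C1CCC(=O)N1I
Why: Hydroxyl-directed trans-hydroalumination of a propargylic alcohol followed by iodinolysis, in which the C6 alkoxide delivers hydride to C5 and ties aluminium to C4 in the five-membered alanate 4, so that iodine replaces aluminium with retention and only the Z-iodide (iodine cis to C6) forms, while the vinyl group, the silyl ether and C6 are untouched.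

Step 3
Reactants: 5 (3S,4Z)-6-[(tert-butyldimethylsilyl)oxy]-5-iodohexa-1,4-dien-3-ol; 6 2-(bromomethyl)acrylic acid
Product: 7 (3S,4Z)-6-[(tert-butyldimethylsilyl)oxy]-5-iodohexa-1,4-dien-3-yl 2-(bromomethyl)prop-2-enoate
Conditions: DCC (1.2 equiv), DMAP (5 mol %), CH2Cl2, 0 °C
Reagents that add atoms: none
Why: Steglich esterification acylates the C6 hydroxyl without breaking the C6–O bond, so the configuration is kept, and the trace of DMAP at 0 °C spares the allylic bromide.

Step 4
Reactants: 7 (3S,4Z)-6-[(tert-butyldimethylsilyl)oxy]-5-iodohexa-1,4-dien-3-yl 2-(bromomethyl)prop-2-enoate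
Product: 8 (5S)-3-(bromomethyl)-5-[(1Z)-3-[(tert-butyldimethylsilyl)oxy]-2-iodoprop-1-en-1-yl]furan-2(5H)-one
Conditions: second-generation Hoveyda–Grubbs catalyst RuCl2(H2IMes)(=CH-C6H4-2-OiPr) (5 mol %), toluene (0.01 M), 80 °C
Reagents that add atoms: none
Why: Ring-closing metathesis, in which the ruthenium carbene loads on the monosubstituted vinyl group and closes on the 1,1-disubstituted acrylate to the five-membered butenolide with loss of ethene, the trisubstituted iodoalkene being inert to metathesis and the neutral medium sparing the acidic C6–H.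

Step 5
Reactants: 9 (2E)-3-methylpent-2-en-4-yn-1-ol
Product: 10 [(2S,3S)-3-ethynyl-3-methyloxiran-2-yl]methanol
Conditions: Ti(OiPr)4 (10 mol %), L-(+)-diisopropyl tartrate (12 mol %), t-BuOOH (1.5 equiv), 4 Å MS, CH2Cl2, −20 °C
Reagents that add atoms: tert-butyl hydroperoxide, CC(C)(C)OO
Why: Katsuki–Sharpless asymmetric epoxidation, in which the L-(+)-tartrate catalyst oxidises the face of the E-allylic alcohol that gives the (2S,3S)-epoxide, so the C10–O bond is made in the configuration that becomes 10R in the target and the alkyne is left alone.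

Step 6
Reactants: 10 [(2S,3S)-3-ethynyl-3-methyloxiran-2-yl]methanol
Product: 11 (3R)-3-methylpent-4-yne-1,3-diol
Conditions: NaAlH2(OCH2CH2OMe)2 (Red-Al, 2.2 equiv), THF, −20 to 0 °C
Reagents that add atoms: none
Why: Alkoxide-directed reductive opening of a 2,3-epoxy alcohol, in which aluminium bound to the primary alkoxide delivers hydride intramolecularly to the less hindered C9 to give the 1,3-diol, and C10 keeps its configuration because its C–O bond is not broken.

Step 7
Reactants: 11 (3R)-3-methylpent-4-yne-1,3-diol
Product: 12 (3R)-3-hydroxy-3-methylpent-4-ynal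
Conditions: TEMPO (10 mol %), PhI(OAc)2 (1.1 equiv), CH2Cl2, 23 °C, used crude
Reagents that add atoms: none
Why: TEMPO/PhI(OAc)2 oxidation (oxoammonium catalysis) stops at the aldehyde, cannot touch the tertiary alcohol, and is mild enough not to dehydrate the β-hydroxy aldehyde.

Step 8
Reactants: 8 (5S)-3-(bromomethyl)-5-[(1Z)-3-[(tert-butyldimethylsilyl)oxy]-2-iodoprop-1-en-1-yl]furan-2(5H)-one; 12 (3R)-3-hydroxy-3-methylpent-4-ynal
Product: 14 (4R,5S)-4-[(1S,3R)-1,3-dihydroxy-3-methylpent-4-yn-1-yl]-5-[(1Z)-3-[(tert-butyldimethylsilyl)oxy]-2-iodoprop-1-en-1-yl]-3-methylideneoxolan-2-one, via allylchromium dichloride 13 (not isolated)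
Conditions: CrCl2 (4 equiv, nickel-free), THF, 0 to 23 °C
Reagents that add atoms: none
Why: Nozaki–Hiyama-type chromium Barbier allylation, in which divalent chromium reduces only the allylic bromide (the vinyl iodide would need nickel) to 13, which adds through C7 to the aldehyde in a chair-like Zimmerman–Traxler transition state on the butenolide face anti to the C6 side chain, so that C7 (R, trans to C6) and C8 (S, anti) are both set from C6 and the double bond moves out to the exocyclic methylene.

Step 9
Reactants: 14 the diol lactone of step 8; 15 methacrylic anhydride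
Product: 16 (1S,3R)-1-[(2S,3R)-2-[(1Z)-3-[(tert-butyldimethylsilyl)oxy]-2-iodoprop-1-en-1-yl]-4-methylidene-5-oxooxolan-3-yl]-3-hydroxy-3-methylpent-4-yn-1-yl 2-methylprop-2-enoate
Conditions: Et3N (3 equiv), DMAP (20 mol %), CH2Cl2, 0 °C
Reagents that add atoms: none
Why: DMAP-catalysed acylation esterifies the secondary C8 alcohol with retention, while the hindered tertiary propargylic C10 alcohol does not react at 0 °C.

Step 10
Reactants: 16 the seco vinyl iodide/terminal alkyne of step 9
Product: 17 (4Z,6R,7R,8S,10R)-15-[(tert-butyldimethylsilyl)oxy]-10-hydroxy-8-(methacryloyloxy)-3-oxogermacra-4,11(13)-dien-1-yn-12,6-olide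
Conditions: PdCl2(PPh3)2 (10 mol %), CuI (10 mol %), Et3N (5 equiv), CO (1 atm), THF, 40 °C, 16 added by syringe pump over 12 h to 1 mM
Reagents that add atoms: carbon monoxide, [C-]#[O+]
Why: Carbonylative Sonogashira coupling run intramolecularly, in which zerovalent palladium inserts into the Z-vinyl iodide with retention, CO insertion gives the acylpalladium and the tethered copper acetylide closes the ten-membered ynone, the CO-free closure being shut off because it would need a nine-membered enyne and pseudo-high dilution holding back dimers, with no stereocenter touched.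

Step 11
Reactants: 17 the ten-membered 4-hydroxy-2-ynone of step 10
Product: 20 goyazensolide, via hydroxy-1,3-diketone 18 (not isolated), via 15-O-TBS-goyazensolide 19 (not isolated)
Conditions: [(t-Bu)2(biphenyl-2-yl)P]Au(NCMe)SbF6 (5 mol %), H2O (2 equiv), 1,4-dioxane, 40 °C; then HF·pyridine, 0 °C
Reagents that add atoms: water, O
Why: Proposed new method: a transannular hydrative cycloisomerisation of a strained ten-membered 4-hydroxy-2-ynone, in which monovalent gold activates the bent C1≡C2 bond, water adds at C1 (the carbon β to the C3 ketone, so substrate polarity and π-acid activation agree) to give 18, the C10 hydroxyl then closes 5-exo on the C3 carbonyl and loss of water forms the C3–O bond of the 3(2H)-furanone and returns the water, making the step a net isomerisation with a 1,3-carbonyl shift that is driven by release of ring strain and keeps C10 intact because its C–O bond is never broken; the closest known reaction type is the gold- or mercury-catalysed cyclisation of open-chain γ-hydroxyalkynones to 3(2H)-furanones, which has not been shown across a medium ring or beside an α-methylene lactone, and fluoride-driven silyl ether cleavage then frees the C15 alcohol in the same flask.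

**Compound list**
1 | acrolein | C=CC=O | starting material
2 | tert-butyldimethyl(prop-2-yn-1-yloxy)silane | C#CCO[Si](C)(C)C(C)(C)C | starting material
3 | (3S)-6-[(tert-butyldimethylsilyl)oxy]hex-1-en-4-yn-3-ol | C=C[C@H](O)C#CCO[Si](C)(C)C(C)(C)C | intermediate
4 | sodium alanate: aluminium bears two 2-methoxyethoxy groups and closes a five-membered ring through O3 and C5 of the (3S)-dienolate (C5 also bears CH2OTBS) | [Na+].COCCO[Al-]1(OCCOC)O[C@@H](C=C)C=C1CO[Si](C)(C)C(C)(C)C | intermediate
5 | (3S,4Z)-6-[(tert-butyldimethylsilyl)oxy]-5-iodohexa-1,4-dien-3-ol | C=C[C@H](O)/C=C(\I)CO[Si](C)(C)C(C)(C)C | intermediate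
6 | 2-(bromomethyl)acrylic acid | C=C(CBr)C(=O)O | starting material
7 | (3S,4Z)-6-[(tert-butyldimethylsilyl)oxy]-5-iodohexa-1,4-dien-3-yl 2-(bromomethyl)prop-2-enoate | C=C[C@H](OC(=O)C(=C)CBr)/C=C(\I)CO[Si](C)(C)C(C)(C)C | intermediate
8 | (5S)-3-(bromomethyl)-5-[(1Z)-3-[(tert-butyldimethylsilyl)oxy]-2-iodoprop-1-en-1-yl]furan-2(5H)-one | BrCC1=C[C@@H](/C=C(\I)CO[Si](C)(C)C(C)(C)C)OC1=O | intermediate
9 | (2E)-3-methylpent-2-en-4-yn-1-ol | C#C/C(C)=C/CO | starting material
10 | [(2S,3S)-3-ethynyl-3-methyloxiran-2-yl]methanol | OC[C@@H]1O[C@@]1(C)C#C | intermediate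
11 | (3R)-3-methylpent-4-yne-1,3-diol | OCC[C@@](C)(O)C#C | intermediate
12 | (3R)-3-hydroxy-3-methylpent-4-ynal | O=CC[C@@](C)(O)C#C | intermediate
13 | {[(5S)-5-[(1Z)-3-[(tert-butyldimethylsilyl)oxy]-2-iodoprop-1-en-1-yl]-2-oxo-2,5-dihydrofuran-3-yl]methyl}chromium dichloride | Cl[Cr](Cl)CC1=C[C@@H](/C=C(\I)CO[Si](C)(C)C(C)(C)C)OC1=O | intermediate
14 | (4R,5S)-4-[(1S,3R)-1,3-dihydroxy-3-methylpent-4-yn-1-yl]-5-[(1Z)-3-[(tert-butyldimethylsilyl)oxy]-2-iodoprop-1-en-1-yl]-3-methylideneoxolan-2-one | C=C1C(=O)O[C@H](/C=C(\I)CO[Si](C)(C)C(C)(C)C)[C@H]1[C@@H](O)C[C@@](C)(O)C#C | intermediate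
15 | methacrylic anhydride | C=C(C)C(=O)OC(=O)C(C)=C | starting material
16 | C8 methacrylate of 14 (6S,7R,8S,10R; Z-iodoalkene; free tertiary C10 alcohol; terminal alkyne) | C=C1C(=O)O[C@H](/C=C(\I)CO[Si](C)(C)C(C)(C)C)[C@H]1[C@@H](OC(=O)C(C)=C)C[C@@](C)(O)C#C | intermediate
17 | (4Z,6R,7R,8S,10R)-15-[(tert-butyldimethylsilyl)oxy]-10-hydroxy-8-(methacryloyloxy)-3-oxogermacra-4,11(13)-dien-1-yn-12,6-olide | C=C(C)C(=O)O[C@H]1C[C@@](C)(O)C#CC(=O)/C(CO[Si](C)(C)C(C)(C)C)=C\[C@H]2OC(=O)C(=C)[C@H]12 | intermediate
18 | (4Z,6R,7R,8S,10R)-15-[(tert-butyldimethylsilyl)oxy]-10-hydroxy-8-(methacryloyloxy)-1,3-dioxogermacra-4,11(13)-dien-12,6-olide | C=C(C)C(=O)O[C@H]1C[C@@](C)(O)C(=O)CC(=O)/C(CO[Si](C)(C)C(C)(C)C)=C\[C@H]2OC(=O)C(=C)[C@H]12 | intermediate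
19 | 15-O-(tert-butyldimethylsilyl)goyazensolide (6R,7R,8S,10R; 4Z) | C=C(C)C(=O)O[C@H]1C[C@@]2(C)OC(=CC2=O)/C(CO[Si](C)(C)C(C)(C)C)=C\[C@H]2OC(=O)C(=C)[C@H]12 | intermediate
20 | goyazensolide (6R,7R,8S,10R; 4Z) | C=C(C)C(=O)O[C@H]1C[C@@]2(C)OC(=CC2=O)/C(CO)=C\[C@H]2OC(=O)C(=C)[C@H]12 | target

**Totals:** 11 steps. The longest linear sequence is 8 steps (1, 2, 3, 4, 8, 9, 10, 11). Steps 5–7 make fragment B and join at step 8.

**Three steps most likely to fail**

Risk 1, the alkynylation of step 1. Acrolein may polymerise under Me2Zn, and the selectivity on this smallest enal is not assured. The fallback sets out from 1 and 2 and comes back at 3. Compound 2 is lithiated with n-BuLi in THF at −78 °C and added to 1 to give the racemic enynol F1. A Sharpless kinetic resolution (Ti(OiPr)4, L-(+)-diisopropyl tartrate, 0.6 equiv t-BuOOH, −20 °C) then epoxidises the vinyl group of the R enantiomer only. This gives the anti epoxy alcohol F2, which is removed by chromatography, and leaves 3 in high enantiomeric purity at the cost of half the material. C6 then comes from a resolution instead of a catalytic addition.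

Risk 2, the ring closure of step 10. A ten-membered ring holding an ynone, a Z-alkene and a trans-fused lactone is strained. Dimerisation, Glaser coupling or interception of the acylpalladium may therefore win. The fallback sets out from 16 and comes back at 17. Heating 16 with Bu3SnOMe in toluene at 60 °C, with removal of methanol, gives the alkynylstannane F3, which can be purified. F3 is then closed by a carbonylative Stille macrocyclisation (Pd2(dba)3, AsPh3, CO 1 atm, THF, 50 °C, syringe pump). This coupling type is established for macrocyclic dienones and ynones. It needs no copper and no amine, so acetylide homocoupling and base-induced side reactions are removed and transmetalation comes from a covalently fixed partner.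

Risk 3, the new transannular cyclisation of step 11. Gold may hydrate slowly or trigger a Meyer–Schuster-type shift, and diketone 18 may fail to close. The fallback uses known chemistry, sets out from 17 and comes back at 19. Diethylamine (1.05 equiv, CH2Cl2, 0 °C) adds to the ynone, which is far more electrophilic than the α-methylene lactone, and any C13 amine adduct reverts on silica gel. The product is the enaminone F4. Treatment with AcOH/H2O/THF at 23 °C hydrolyses F4 to the 1,3-diketone, which cyclodehydrates to 19. This is the classical amine route from 4-hydroxy-2-ynones to 3(2H)-furanones. Compound 19 is then desilylated with HF·pyridine as in step 11.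

**Further compounds**
F1 | step 1 | racemic 6-[(tert-butyldimethylsilyl)oxy]hex-1-en-4-yn-3-ol | C=CC(O)C#CCO[Si](C)(C)C(C)(C)C
F2 | step 1 | (1S)-4-[(tert-butyldimethylsilyl)oxy]-1-[(2R)-oxiran-2-yl]but-2-yn-1-ol | O[C@@H](C#CCO[Si](C)(C)C(C)(C)C)[C@H]1CO1
F3 | step 10 | tributylstannyl alkyne derived from 16 (Bu3Sn on the terminal alkyne carbon C2, all else as in 16) | C=C1C(=O)O[C@H](/C=C(\I)CO[Si](C)(C)C(C)(C)C)[C@H]1[C@@H](OC(=O)C(C)=C)C[C@@](C)(O)C#C[Sn](CCCC)(CCCC)CCCC
F4 | step 11 | (1E,4Z,6R,7R,8S,10R)-15-[(tert-butyldimethylsilyl)oxy]-1-(diethylamino)-10-hydroxy-8-(methacryloyloxy)-3-oxogermacra-1,4,11(13)-trien-12,6-olide | C=C(C)C(=O)O[C@H]1C[C@@](C)(O)/C(N(CC)CC)=C\C(=O)/C(CO[Si](C)(C)C(C)(C)C)=C\[C@H]2OC(=O)C(=C)[C@H]12
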